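**Plan**
- Retrosynthesis: after removal of five MOM ethers, ring C is cut in one step at O1–C8a and C4–C4a. This gives a ring A aryne (C4a≡C8a) and an (S)-3-hydroxy-3-phenylpropanoic acid derivative, used as its Weinreb amide.
- Enabling feature: O1 and the C4 carbonyl sit on the adjacent ring A carbons C8a and C4a; the C5 oxygen flanks C4a and polarises the aryne; C2 is a carbinol carbon that is available enantiopure.
- The silyl triflate aryne precursor is cut at the two ring A–CH2 bonds (C6 and C8, twofold Negishi) back to dibrominated methyl 2,6-dihydroxy-4-methoxybenzoate, whose ester blocks the future C4a. Each arm is cut at its diarylmethane bond (Negishi).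
- Forward: arm (steps 1–5), ring A core (6–7), twofold coupling (8), ester → H → Br → SiMe3/OTf (9–11), annulation closing ring C (13), deprotection (14). All benzene rings are bought; ring C is the only ring formed.
- Stereochemistry: the single stereocentre C2 comes from commercial ethyl (S)-3-hydroxy-3-phenylpropanoate; its C–O bond is never broken and the ketone appears only on acidic quench.

Key step: step 13

Notation: "arm" = 2-(methoxymethoxy)-5-[2-(methoxymethoxy)benzyl]benzyl, i.e. a CH2 on C1 of a benzene ring that carries OCH2OCH3 at C2 and a 2-(methoxymethoxy)benzyl group at C5; chromanone atoms are numbered O1, C2, C3, C4, C4a, C5–C8, C8a.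

Assumption: the C2 descriptor of the target is read as S, and 5-bromo-2-hydroxybenzyl alcohol is treated as a purchasable starting material (otherwise one NaBH4 reduction from 5-bromosalicylaldehyde).

**Step 1**
Reactants: 1 2-hydroxybenzyl alcohol
Product: 2 [2-(methoxymethoxy)phenyl]methanol
Conditions: NaH (1.0 equiv), THF/DMF, 0 °C; MOMCl (1.0 equiv), 0 °C → rt
Reagents that add atoms: chloromethyl methyl ether, COCCl
Why: One equivalent of NaH deprotonates only the far more acidic phenol, and the phenoxide is O-alkylated by MOMCl (Williamson-type acetal ether formation).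

**Step 2**
Reactants: 2 [2-(methoxymethoxy)phenyl]methanol
Product: 3 1-(chloromethyl)-2-(methoxymethoxy)benzene
Conditions: PPh3, N-chlorosuccinimide, CH2Cl2, 0 °C → rt; used without storage
Reagents that add atoms: N-chlorosuccinimide, O=C1CCC(=O)N1Cl
Why: Appel-type chlorination converts the primary benzylic alcohol into the chloride under neutral conditions that should leave the acid-labile MOM acetal intact.

**Step 3**
Reactants: 4 5-bromo-2-hydroxybenzyl alcohol
Product: 5 [5-bromo-2-(methoxymethoxy)phenyl]methanol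
Conditions: NaH (1.0 equiv), THF/DMF, 0 °C; MOMCl (1.0 equiv), 0 °C → rt
Reagents that add atoms: chloromethyl methyl ether, COCCl
Why: Selective phenoxide formation and O-alkylation as in step 1 (Williamson-type MOM protection); the aryl bromide and the benzylic alcohol are untouched.

**Step 4**
Reactants: 3 1-(chloromethyl)-2-(methoxymethoxy)benzene; 5 [5-bromo-2-(methoxymethoxy)phenyl]methanol
Product: 7 {2-(methoxymethoxy)-5-[2-(methoxymethoxy)benzyl]phenyl}methanol, via benzylic zinc chloride 6 (not isolated)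
Conditions: 3 (1.6 equiv), Zn dust, LiCl, THF, 25 °C; then 5, Pd(OAc)2 (2 mol %), SPhos (4 mol %), THF, 25 → 50 °C
Reagents that add atoms: none
Why: LiCl-assisted zinc insertion gives a benzylic zinc chloride that should couple with the aryl bromide in a Negishi reaction; organozinc halides are protonated only slowly by an alcohol, so the free hydroxymethyl group is tolerated with the reagent in excess.

**Step 5**
Reactants: 7 {2-(methoxymethoxy)-5-[2-(methoxymethoxy)benzyl]phenyl}methanol
Product: 8 2-(chloromethyl)-1-(methoxymethoxy)-4-[2-(methoxymethoxy)benzyl]benzene (arm chloride)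
Conditions: PPh3, N-chlorosuccinimide, CH2Cl2, 0 °C → rt; used without storage
Reagents that add atoms: N-chlorosuccinimide, O=C1CCC(=O)N1Cl
Why: Appel-type chlorination of the benzylic alcohol under neutral conditions, compatible with both MOM ethers.

**Step 6**
Reactants: 9 methyl 2,6-dihydroxy-4-methoxybenzoate
Product: 10 methyl 3,5-dibromo-2,6-dihydroxy-4-methoxybenzoate
Conditions: N-bromosuccinimide (2.05 equiv), MeCN, 0 °C → rt
Reagents that add atoms: N-bromosuccinimide, O=C1CCC(=O)N1Br
Why: Electrophilic aromatic bromination; C3 and C5 are the only free ring positions and are activated by all three oxygens, while the ester occupies the carbon between the two hydroxyls.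

**Step 7**
Reactants: 10 methyl 3,5-dibromo-2,6-dihydroxy-4-methoxybenzoate
Product: 12 methyl 2-acetoxy-3,5-dibromo-4-methoxy-6-(methoxymethoxy)benzoate, via mono-MOM phenol 11 (not isolated)
Conditions: MOMCl (1.1 equiv), i-Pr2NEt, CH2Cl2, 0 °C; then Ac2O, DMAP (cat.), 25 °C
Reagents that add atoms: chloromethyl methyl ether, COCCl; acetic anhydride, CC(=O)OC(C)=O
Why: After the first O-alkylation the remaining hydroxyl is held in a hydrogen bond to the ester carbonyl and resists MOMCl/amine, so mono-protection should be selective; DMAP-catalysed acetylation then removes the acidic proton before the organozinc step.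

**Step 8**
Reactants: 8 arm chloride; 12 methyl 2-acetoxy-3,5-dibromo-4-methoxy-6-(methoxymethoxy)benzoate
Product: 14 methyl 2-acetoxy-4-methoxy-6-(methoxymethoxy)-3,5-bis(arm)benzoate, via arm zinc chloride 13 (not isolated)
Conditions: 8 (2.6 equiv), Zn dust, LiCl, THF, 25 °C; then 12, Pd(OAc)2 (5 mol %), SPhos (10 mol %), THF, 50 °C
Reagents that add atoms: none
Why: Twofold Negishi coupling; SPhos-ligated palladium inserts into doubly ortho-substituted aryl bromides, the ester and acetate are inert to benzylic zinc halides, and both make the ring less electron-rich for oxidative addition.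

**Step 9**
Reactants: 14 methyl 2-acetoxy-4-methoxy-6-(methoxymethoxy)-3,5-bis(arm)benzoate
Product: 16 3-methoxy-5-(methoxymethoxy)-2,4-bis(arm)phenol, via salicylic acid 15 (not isolated)
Conditions: KOH, DMSO/H2O, 90 °C; then AcOH to pH 5, 60 °C
Reagents that add atoms: none
Why: Saponification removes the acetate and the methyl ester, and the resulting phloroglucinol-type 2-hydroxy-4,6-dialkoxybenzoic acid should lose CO2 by ipso-protonation (protodecarboxylation) at pH 5, which is too mild to cleave the MOM acetals.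

**Step 10**
Reactants: 16 3-methoxy-5-(methoxymethoxy)-2,4-bis(arm)phenol
Product: 17 2-bromo-5-methoxy-3-(methoxymethoxy)-4,6-bis(arm)phenol
Conditions: N-bromosuccinimide (1.0 equiv), CH2Cl2, −78 → −20 °C
Reagents that add atoms: N-bromosuccinimide, O=C1CCC(=O)N1Br
Why: Electrophilic bromination at the only open ring A position, which is ortho to OH and OMOM and para to OMe; the MOM-capped arm rings are far less nucleophilic than this free phenol.

**Step 11**
Reactants: 17 2-bromo-5-methoxy-3-(methoxymethoxy)-4,6-bis(arm)phenol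
Product: 20 5-methoxy-3-(methoxymethoxy)-4,6-bis(arm)-2-(trimethylsilyl)phenyl trifluoromethanesulfonate, via aryl trimethylsilyl ether 18 (not isolated), via lithium 2-silylphenoxide 19 (not isolated)
Conditions: (Me3Si)2NH, THF, 65 °C, then evaporation; n-BuLi, THF, −78 °C; Tf2O, −78 → 0 °C
Reagents that add atoms: hexamethyldisilazane, C[Si](C)(C)N[Si](C)(C)C; trifluoromethanesulfonic anhydride, O=S(=O)(OS(=O)(=O)C(F)(F)F)C(F)(F)F
Why: O-silylation, bromine–lithium exchange and 1,3 O→C silyl shift (retro-Brook rearrangement) should place SiMe3 on the carbon between the two oxygens and leave a lithium phenoxide that is triflated in the same flask; exchange at −78 °C outruns MOM-directed or benzylic deprotonation.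

**Step 12**
Reactants: 21 ethyl (S)-3-hydroxy-3-phenylpropanoate
Product: 22 (S)-3-hydroxy-N-methoxy-N-methyl-3-phenylpropanamide
Conditions: MeNH(OMe)·HCl, i-PrMgCl, THF, −20 → 0 °C
Reagents that add atoms: N,O-dimethylhydroxylamine hydrochloride, CNOC.Cl
Why: Aminolysis of the ester by the magnesium amide of N,O-dimethylhydroxylamine (Weinreb amide formation) proceeds with the secondary alcohol masked as its magnesium alkoxide; the carbinol carbon is not involved, so the (S) configuration is kept.

**Step 13**
Reactants: 20 5-methoxy-3-(methoxymethoxy)-4,6-bis(arm)-2-(trimethylsilyl)phenyl trifluoromethanesulfonate; 22 (S)-3-hydroxy-N-methoxy-N-methyl-3-phenylpropanamide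
Product: 26 (2S)-7-methoxy-5-(methoxymethoxy)-6,8-bis(arm)-2-phenylchroman-4-one, via potassium alkoxide 23 (not isolated), via aryne 24 (not isolated), via hemiaminal alkoxide 25 (not isolated)
Conditions: 22 (1.5 equiv), KH (1.5 equiv), THF, 0 °C; then 20, KF, 18-crown-6, THF, 0 → 25 °C; AcOH then H2O, 0 °C
Reagents that add atoms: none
Why: Proposed new method: fluoride removes SiMe3 and triflate departs to give the C4a≡C8a aryne, the pre-formed potassium alkoxide adds at C8a (O1–C8a), and the C4a aryl anion adds to the tethered Weinreb amide carbonyl (C4–C4a) to give a tetrahedral hemiaminal alkoxide that collapses to the ketone only on acidic quench. The closest known reaction types are the fluoride-induced annulation of arynes with salicylate esters to xanthones and the Parham cyclisation of aryllithiums onto Weinreb amides to chroman-4-ones; an aliphatic β-alkoxide as the oxygen nucleophile in such an annulation is not established. Ring C closes by 6-exo-trig attack of the aryl anion on the amide carbonyl. No stereocentre is created in the product: C2 is introduced as (S) and its C–O bond is never broken, so it is carried over with retention, while C4 is only transiently tetrahedral. The step needs regioselective addition to the unsymmetrical aryne, which the inductively withdrawing C5–OMOM group next to C4a should secure by directing the nucleophile to the distal C8a and the charge to C4a, against the weaker steric bias of the C8 benzyl arm. Using an alkoxide with no O–H present denies the aryl anion a proton source, and the amide (in place of an ester) resists retro-aldol cleavage and releases no alkoxide base, so the flavanone is never exposed to base and cannot racemise by ring opening to a chalcone.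

**Step 14**
Reactants: 26 (2S)-7-methoxy-5-(methoxymethoxy)-6,8-bis(arm)-2-phenylchroman-4-one
Product: 27 5''-(2''''-hydroxybenzyl)uvarinol, (2S)-5-hydroxy-6,8-bis[2-hydroxy-5-(2-hydroxybenzyl)benzyl]-7-methoxy-2-phenylchroman-4-one
Conditions: HCl (dilute), MeOH, 40 °C
Reagents that add atoms: none
Why: Acid-catalysed acetal exchange (MOM cleavage) should transfer the five methoxymethyl groups to methanol; the flavanone C2–O bond and the diarylmethane links are stable to dilute acid at this temperature, so the (S) centre is retained.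

**Compound list**
1 | 2-hydroxybenzyl alcohol | OCc1ccccc1O | starting material
2 | [2-(methoxymethoxy)phenyl]methanol | OCc1ccccc1OCOC | intermediate
3 | 1-(chloromethyl)-2-(methoxymethoxy)benzene | ClCc1ccccc1OCOC | intermediate
4 | 5-bromo-2-hydroxybenzyl alcohol | OCc1cc(Br)ccc1O | starting material
5 | [5-bromo-2-(methoxymethoxy)phenyl]methanol | OCc1cc(Br)ccc1OCOC | intermediate
6 | [2-(methoxymethoxy)benzyl]zinc chloride | Cl[Zn]Cc1ccccc1OCOC | intermediate (not isolated)
7 | {2-(methoxymethoxy)-5-[2-(methoxymethoxy)benzyl]phenyl}methanol | OCc1cc(Cc2ccccc2OCOC)ccc1OCOC | intermediate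
8 | 2-(chloromethyl)-1-(methoxymethoxy)-4-[2-(methoxymethoxy)benzyl]benzene (arm chloride) | ClCc1cc(Cc2ccccc2OCOC)ccc1OCOC | intermediate
9 | methyl 2,6-dihydroxy-4-methoxybenzoate | COC(=O)c1c(O)cc(OC)cc1O | starting material
10 | methyl 3,5-dibromo-2,6-dihydroxy-4-methoxybenzoate | COC(=O)c1c(O)c(Br)c(OC)c(Br)c1O | intermediate
11 | methyl 3,5-dibromo-2-hydroxy-4-methoxy-6-(methoxymethoxy)benzoate | COC(=O)c1c(O)c(Br)c(OC)c(Br)c1OCOC | intermediate (not isolated)
12 | methyl 2-acetoxy-3,5-dibromo-4-methoxy-6-(methoxymethoxy)benzoate | COC(=O)c1c(OC(C)=O)c(Br)c(OC)c(Br)c1OCOC | intermediate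
13 | {2-(methoxymethoxy)-5-[2-(methoxymethoxy)benzyl]benzyl}zinc chloride | Cl[Zn]Cc1cc(Cc2ccccc2OCOC)ccc1OCOC | intermediate (not isolated)
14 | methyl 2-acetoxy-4-methoxy-6-(methoxymethoxy)-3,5-bis(arm)benzoate | COC(=O)c1c(OC(C)=O)c(Cc2cc(Cc3ccccc3OCOC)ccc2OCOC)c(OC)c(Cc2cc(Cc3ccccc3OCOC)ccc2OCOC)c1OCOC | intermediate
15 | 2-hydroxy-4-methoxy-6-(methoxymethoxy)-3,5-bis(arm)benzoic acid | OC(=O)c1c(O)c(Cc2cc(Cc3ccccc3OCOC)ccc2OCOC)c(OC)c(Cc2cc(Cc3ccccc3OCOC)ccc2OCOC)c1OCOC | intermediate (not isolated)
16 | 3-methoxy-5-(methoxymethoxy)-2,4-bis(arm)phenol | Oc1cc(OCOC)c(Cc2cc(Cc3ccccc3OCOC)ccc2OCOC)c(OC)c1Cc1cc(Cc2ccccc2OCOC)ccc1OCOC | intermediate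
17 | 2-bromo-5-methoxy-3-(methoxymethoxy)-4,6-bis(arm)phenol | Oc1c(Br)c(OCOC)c(Cc2cc(Cc3ccccc3OCOC)ccc2OCOC)c(OC)c1Cc1cc(Cc2ccccc2OCOC)ccc1OCOC | intermediate
18 | [2-bromo-5-methoxy-3-(methoxymethoxy)-4,6-bis(arm)phenoxy]trimethylsilane | C[Si](C)(C)Oc1c(Br)c(OCOC)c(Cc2cc(Cc3ccccc3OCOC)ccc2OCOC)c(OC)c1Cc1cc(Cc2ccccc2OCOC)ccc1OCOC | intermediate (not isolated)
19 | lithium 5-methoxy-3-(methoxymethoxy)-4,6-bis(arm)-2-(trimethylsilyl)phenoxide | [Li+].[O-]c1c([Si](C)(C)C)c(OCOC)c(Cc2cc(Cc3ccccc3OCOC)ccc2OCOC)c(OC)c1Cc1cc(Cc2ccccc2OCOC)ccc1OCOC | intermediate (not isolated)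
20 | 5-methoxy-3-(methoxymethoxy)-4,6-bis(arm)-2-(trimethylsilyl)phenyl trifluoromethanesulfonate | COc1c(Cc2cc(Cc3ccccc3OCOC)ccc2OCOC)c(OCOC)c([Si](C)(C)C)c(OS(=O)(=O)C(F)(F)F)c1Cc1cc(Cc2ccccc2OCOC)ccc1OCOC | intermediate
21 | ethyl (S)-3-hydroxy-3-phenylpropanoate | O[C@H](c1ccccc1)CC(=O)OCC | starting material
22 | (S)-3-hydroxy-N-methoxy-N-methyl-3-phenylpropanamide | O[C@H](c1ccccc1)CC(=O)N(C)OC | intermediate
23 | potassium (S)-3-[methoxy(methyl)amino]-3-oxo-1-phenylpropan-1-olate | [K+].[O-][C@H](c1ccccc1)CC(=O)N(C)OC | intermediate (not isolated)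
24 | 5-methoxy-3-(methoxymethoxy)-4,6-bis(arm)-1,2-didehydrobenzene (aryne) | COC1=C(Cc2cc(Cc3ccccc3OCOC)ccc2OCOC)C#CC(OCOC)=C1Cc1cc(Cc2ccccc2OCOC)ccc1OCOC | intermediate (not isolated)
25 | potassium (2S)-7-methoxy-4-[methoxy(methyl)amino]-5-(methoxymethoxy)-6,8-bis(arm)-2-phenylchroman-4-olate | [K+].COc1c(Cc3cc(Cc4ccccc4OCOC)ccc3OCOC)c(OCOC)c2c(c1Cc1cc(Cc3ccccc3OCOC)ccc1OCOC)O[C@H](c1ccccc1)CC2([O-])N(C)OC | intermediate (not isolated)
26 | (2S)-7-methoxy-5-(methoxymethoxy)-6,8-bis(arm)-2-phenylchroman-4-one | COc1c(Cc3cc(Cc4ccccc4OCOC)ccc3OCOC)c(OCOC)c2c(c1Cc1cc(Cc3ccccc3OCOC)ccc1OCOC)O[C@H](c1ccccc1)CC2=O | intermediate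
27 | 5''-(2''''-hydroxybenzyl)uvarinol, (2S)-5-hydroxy-6,8-bis[2-hydroxy-5-(2-hydroxybenzyl)benzyl]-7-methoxy-2-phenylchroman-4-one | COc1c(Cc2cc(Cc3ccccc3O)ccc2O)c(O)c2c(c1Cc1cc(Cc3ccccc3O)ccc1O)O[C@H](c1ccccc1)CC2=O | target

**Step count**
Total: 14 steps. Longest linear sequence: 10 steps (1, 2, 4, 5, 8, 9, 10, 11, 13, 14).

**Steps most likely to fail**

1. Step 13 (new method). Proton transfer to the C4a aryl anion (from the C3 methylene of the tether, adventitious water or the crown ether) may outrun its addition to the amide and stop the sequence at the O-arylation stage. The alkoxide may also add at the wrong aryne carbon or cleave the triflate at sulfur. The fallback uses known chemistry, sets out from bromophenol 17 and returns at 26. The commercial (R)-enantiomer of 21 is converted under the conditions of step 12 into (R)-3-hydroxy-N-methoxy-N-methyl-3-phenylpropanamide F1. Mitsunobu etherification of 17 with F1 (PPh3, diisopropyl azodicarboxylate, toluene, 0 °C → rt) forms the O1–C2 bond with inversion and should give the (S)-configured aryl ether F2. Bromine–lithium exchange (n-BuLi, THF, −78 °C) followed by Parham cyclisation of the aryllithium onto the Weinreb amide gives the lithium hemiaminal alkoxide F3, which releases 26 on AcOH quench.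

2. Step 8. Oxidative addition at the second, doubly ortho-substituted C–Br bond may be slow, so that protodebromination or homocoupling of the benzylic zinc reagent consumes the arm. The fallback sets out from 9 and 8 and returns at 16. The dilithium phenoxide of 9 (LiOt-Bu, toluene, 80 °C) is C-benzylated twice by 8 in a Claisen-type ortho-alkylation of a non-solvated phenoxide, giving methyl 2,6-dihydroxy-4-methoxy-3,5-bis(arm)benzoate F4. Hydrogen-bond-controlled mono-protection (MOMCl, i-Pr2NEt, CH2Cl2, 0 °C) gives methyl 2-hydroxy-4-methoxy-6-(methoxymethoxy)-3,5-bis(arm)benzoate F5. F5 is carried through the conditions of step 9 (via 15) to 16.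

3. Step 11. n-BuLi may attack silicon or deprotonate a diarylmethane CH2 instead of exchanging bromine, and triflation of the very hindered phenoxide may stall. The fallback replaces halogen–metal exchange by carbamate-directed ortho-metalation, sets out from 16 (omitting step 10) and returns at 20. Isopropyl isocyanate with catalytic Et3N converts 16 into 3-methoxy-5-(methoxymethoxy)-2,4-bis(arm)phenyl N-isopropylcarbamate F6. Transient N-silylation (Me3SiOTf, TMEDA), ortho-lithiation between the carbamate and the MOM ether (n-BuLi, TMEDA, −78 °C) and Me3SiCl give the 2-(trimethylsilyl)aryl carbamate F7. DBU and Et2NH in MeCN at 40 °C release 5-methoxy-3-(methoxymethoxy)-4,6-bis(arm)-2-(trimethylsilyl)phenol F8, which is triflated in the same flask with PhNTf2 to give 20.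

**Further compounds**
F1 | step 13 | (R)-3-hydroxy-N-methoxy-N-methyl-3-phenylpropanamide | O[C@@H](c1ccccc1)CC(=O)N(C)OC
F2 | step 13 | (3S)-3-[2-bromo-5-methoxy-3-(methoxymethoxy)-4,6-bis(arm)phenoxy]-N-methoxy-N-methyl-3-phenylpropanamide | COc1c(Cc2cc(Cc3ccccc3OCOC)ccc2OCOC)c(OCOC)c(Br)c(O[C@H](c2ccccc2)CC(=O)N(C)OC)c1Cc1cc(Cc2ccccc2OCOC)ccc1OCOC
F3 | step 13 | lithium (2S)-7-methoxy-4-[methoxy(methyl)amino]-5-(methoxymethoxy)-6,8-bis(arm)-2-phenylchroman-4-olate | [Li+].COc1c(Cc3cc(Cc4ccccc4OCOC)ccc3OCOC)c(OCOC)c2c(c1Cc1cc(Cc3ccccc3OCOC)ccc1OCOC)O[C@H](c1ccccc1)CC2([O-])N(C)OC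
F4 | step 8 | methyl 2,6-dihydroxy-4-methoxy-3,5-bis(arm)benzoate | COC(=O)c1c(O)c(Cc2cc(Cc3ccccc3OCOC)ccc2OCOC)c(OC)c(Cc2cc(Cc3ccccc3OCOC)ccc2OCOC)c1O
F5 | step 8 | methyl 2-hydroxy-4-methoxy-6-(methoxymethoxy)-3,5-bis(arm)benzoate | COC(=O)c1c(O)c(Cc2cc(Cc3ccccc3OCOC)ccc2OCOC)c(OC)c(Cc2cc(Cc3ccccc3OCOC)ccc2OCOC)c1OCOC
F6 | step 11 | 3-methoxy-5-(methoxymethoxy)-2,4-bis(arm)phenyl N-isopropylcarbamate | CC(C)NC(=O)Oc1cc(OCOC)c(Cc2cc(Cc3ccccc3OCOC)ccc2OCOC)c(OC)c1Cc1cc(Cc2ccccc2OCOC)ccc1OCOC
F7 | step 11 | 5-methoxy-3-(methoxymethoxy)-4,6-bis(arm)-2-(trimethylsilyl)phenyl N-isopropylcarbamate | CC(C)NC(=O)Oc1c([Si](C)(C)C)c(OCOC)c(Cc2cc(Cc3ccccc3OCOC)ccc2OCOC)c(OC)c1Cc1cc(Cc2ccccc2OCOC)ccc1OCOC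
F8 | step 11 | 5-methoxy-3-(methoxymethoxy)-4,6-bis(arm)-2-(trimethylsilyl)phenol | Oc1c([Si](C)(C)C)c(OCOC)c(Cc2cc(Cc3ccccc3OCOC)ccc2OCOC)c(OC)c1Cc1cc(Cc2ccccc2OCOC)ccc1OCOC
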